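**Strategy.** The route rests on cutting the diaryl ether oxygen that joins C3 of ring A (the methoxy ring) to C4 of ring B (the para-phenylene). Both carbons belong to unactivated arenes, so the bond is re-drawn as an aryl benzoate. A 20-membered macrolactone is made by ordinary esterification of the ring A phenol with the ring B carboxylic acid and is then contracted by nickel-catalysed loss of CO. That single operation joins the ring B ipso carbon to the ring A oxygen and sets the 19-membered ring. The precursor already holds both CH2CH2 bridges, the ether between ring C (phenol ring) and ring D (meta-phenylene), and the ring C phenol as its benzyl ether.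

Key step: step 9

Remark: both Wittig steps give E/Z mixtures that are carried on unseparated because step 6 saturates both alkenes; ylides, activated acyl species and organonickel species are treated as mechanism within one reaction; phosphonium salt 4 is a catalogue compound.

**Step 1**
Reactants: 1 4-benzyloxy-3-hydroxybenzaldehyde; 2 3-(hydroxymethyl)phenylboronic acid (2 equiv)
Product: 3 4-(benzyloxy)-3-[3-(hydroxymethyl)phenoxy]benzaldehyde
Conditions: Cu(OAc)2 (1 equiv), pyridine (5 equiv), 4 Å MS, CH2Cl2, air, rt
Reagents that add atoms: none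
Why: Chan–Lam coupling, in which the phenol of 1 is arylated through an aryl copper phenoxide much faster than the aliphatic hydroxyl of 2, the aldehyde and benzyl ether are inert, and air returns copper to the divalent state.

**Step 2**
Reactants: 3 4-(benzyloxy)-3-[3-(hydroxymethyl)phenoxy]benzaldehyde; 4 [4-(methoxycarbonyl)benzyl]triphenylphosphonium bromide
Product: 5 methyl 4-[2-[4-(benzyloxy)-3-[3-(hydroxymethyl)phenoxy]phenyl]ethenyl]benzoate (E/Z mixture)
Conditions: K2CO3, 18-crown-6 (cat.), CH2Cl2, reflux
Reagents that add atoms: none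
Why: Wittig olefination of the ring C aldehyde by the ester-stabilised benzylic phosphonium salt under solid–liquid carbonate conditions, which are too mild to touch the methyl ester, the free benzylic alcohol or the benzyl ether.

**Step 3**
Reactants: 5 methyl 4-[2-[4-(benzyloxy)-3-[3-(hydroxymethyl)phenoxy]phenyl]ethenyl]benzoate
Product: 6 [3-[2-(benzyloxy)-5-[2-[4-(methoxycarbonyl)phenyl]ethenyl]phenoxy]benzyl]triphenylphosphonium bromide (E/Z mixture)
Conditions: PPh3·HBr, MeCN, reflux
Reagents that add atoms: triphenylphosphine hydrobromide, [Br-].c1ccc(cc1)[PH+](c1ccccc1)c1ccccc1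
Why: direct acid-promoted substitution of a benzylic hydroxyl by triphenylphosphine, a standard one-step entry to benzyltriphenylphosphonium bromides that should leave the aryl benzyl ether, the ester and the stilbene untouched.

**Step 4**
Reactants: 7 isovanillin (3-hydroxy-4-methoxybenzaldehyde)
Product: 8 3-[(tert-butyldimethylsilyl)oxy]-4-methoxybenzaldehyde
Conditions: TBSCl, imidazole, DMF, rt
Reagents that add atoms: tert-butyldimethylsilyl chloride (TBSCl), CC(C)(C)[Si](C)(C)Cl
Why: routine phenol silylation that masks the acidic hydroxyl for the carbonate-mediated Wittig step and is later lost in the saponification flask at no cost in steps.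

**Step 5**
Reactants: 6 [3-[2-(benzyloxy)-5-[2-[4-(methoxycarbonyl)phenyl]ethenyl]phenoxy]benzyl]triphenylphosphonium bromide; 8 3-[(tert-butyldimethylsilyl)oxy]-4-methoxybenzaldehyde
Product: 9 methyl 4-[2-[4-(benzyloxy)-3-[3-[2-[3-[(tert-butyldimethylsilyl)oxy]-4-methoxyphenyl]ethenyl]phenoxy]phenyl]ethenyl]benzoate (mixture of alkene isomers)
Conditions: K2CO3, 18-crown-6 (cat.), CH2Cl2, reflux
Reagents that add atoms: none
Why: second Wittig olefination under the same anhydrous carbonate conditions, which joins the ring D benzylic carbon to the ring A aldehyde carbon while the methyl ester and aryl silyl ether survive.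

**Step 6**
Reactants: 9 methyl 4-[2-[4-(benzyloxy)-3-[3-[2-[3-[(tert-butyldimethylsilyl)oxy]-4-methoxyphenyl]ethenyl]phenoxy]phenyl]ethenyl]benzoate
Product: 10 methyl 4-[2-[4-(benzyloxy)-3-[3-[2-[3-[(tert-butyldimethylsilyl)oxy]-4-methoxyphenyl]ethyl]phenoxy]phenyl]ethyl]benzoate
Conditions: H2 (1 atm), 10% Pd/C, Ph2S (0.01 equiv), EtOAc, rt
Reagents that add atoms: none
Why: catalytic hydrogenation over sulfide-poisoned palladium, which should saturate both disubstituted alkenes while hydrogenolysis of the aryl benzyl ether is suppressed and the silyl ether and ester are inert.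

**Step 7**
Reactants: 10 methyl 4-[2-[4-(benzyloxy)-3-[3-[2-[3-[(tert-butyldimethylsilyl)oxy]-4-methoxyphenyl]ethyl]phenoxy]phenyl]ethyl]benzoate
Product: 12 4-[2-[4-(benzyloxy)-3-[3-[2-(3-hydroxy-4-methoxyphenyl)ethyl]phenoxy]phenyl]ethyl]benzoic acid, via phenol methyl ester 11 (not isolated)
Conditions: LiOH·H2O (6 equiv), THF/MeOH/H2O, 50 °C; then 1 M HCl
Reagents that add atoms: lithium hydroxide (LiOH), [Li+].[OH-]
Why: hydroxide first cleaves the aryl silyl ether (phenoxide is a good leaving group on silicon) and then saponifies the methyl benzoate by acyl substitution, while benzyl, methyl and diaryl ethers are stable to base.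

**Step 8**
Reactants: 12 4-[2-[4-(benzyloxy)-3-[3-[2-(3-hydroxy-4-methoxyphenyl)ethyl]phenoxy]phenyl]ethyl]benzoic acid
Product: 13 20-membered macrolactone, in which the ring A oxygen at C3 is acylated by the ring B carboxyl and the ring C phenol is a benzyl ether
Conditions: DCC, DMAP, DMAP·HCl, CHCl3, reflux, syringe-pump addition (final 1 mM)
Reagents that add atoms: none
Why: Steglich esterification run as a high-dilution macrolactonization (Keck variant), in which the carbodiimide activates only the carboxylic acid, DMAP relays the acyl group to the single free phenol, DMAP·HCl suppresses N-acylurea formation, and slow addition favours ring closure over oligomers.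

**Step 9**
Reactants: 13 20-membered macrolactone
Product: 14 O-benzyl ether of the target (19-membered bis(bibenzyl) diaryl ether)
Conditions: Ni(cod)2 (20 mol%), 3,4-bis(dicyclohexylphosphino)thiophene (40 mol%), anhydrous K3PO4 (1.5 equiv), toluene (0.02 M), 150 °C, sealed tube
Reagents that add atoms: none
Why: Proposed new method: zerovalent nickel carrying the electron-rich chelating diphosphine should insert into the acyl C–O bond of the aryl benzoate, the ring B aryl group should migrate from the carbonyl carbon to nickel, CO should leave, and C–O reductive elimination from the aryl(aryloxy)nickel species, in which nickel is divalent, should give the ether. The closest known reaction type is the nickel- or palladium-catalysed decarbonylative etherification of aryl azinecarboxylates with this ligand; a carbocyclic benzoate lacks the ring nitrogen that assists those substrates, and a macrocyclic ester has not been contracted in this way, hence the raised catalyst loading. The 19-membered ring is formed by ring contraction and not by cyclisation: the ring A oxygen and the ring B ipso carbon stay on one nickel atom inside the existing 20-membered ring, so no end-to-end encounter is needed. No stereocentre is formed. The step needs the acyl C–O bond to react before the diaryl ether, aryl methyl ether and benzyl ether C–O bonds, which the far higher reactivity of an aryl ester toward zerovalent nickel should secure. It also needs the absence of any free phenol that could exchange with the nickel aryloxide, which the benzyl ether on ring C and the moderate dilution secure.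

**Step 10**
Reactants: 14 O-benzyl ether of the target
Product: 15 target, CNP0132125.0
Conditions: H2 (1 atm), 10% Pd/C, EtOAc/MeOH, rt
Reagents that add atoms: none
Why: hydrogenolysis of the aryl benzyl ether over unpoisoned palladium, under which the diaryl ethers, the methyl ether and the bibenzyl bridges are inert.

**Compound list**

1 | 4-benzyloxy-3-hydroxybenzaldehyde | O=Cc1ccc(OCc2ccccc2)c(O)c1 | starting material
2 | 3-(hydroxymethyl)phenylboronic acid | OCc1cccc(B(O)O)c1 | starting material
3 | 4-(benzyloxy)-3-[3-(hydroxymethyl)phenoxy]benzaldehyde | O=Cc1ccc(OCc2ccccc2)c(Oc2cccc(CO)c2)c1 | intermediate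
4 | [4-(methoxycarbonyl)benzyl]triphenylphosphonium bromide | COC(=O)c1ccc(C[P+](c2ccccc2)(c2ccccc2)c2ccccc2)cc1.[Br-] | starting material
5 | methyl 4-[2-[4-(benzyloxy)-3-[3-(hydroxymethyl)phenoxy]phenyl]ethenyl]benzoate (E/Z mixture, geometry undefined) | COC(=O)c1ccc(C=Cc2ccc(OCc3ccccc3)c(Oc3cccc(CO)c3)c2)cc1 | intermediate
6 | [3-[2-(benzyloxy)-5-[2-[4-(methoxycarbonyl)phenyl]ethenyl]phenoxy]benzyl]triphenylphosphonium bromide (E/Z mixture) | COC(=O)c1ccc(C=Cc2ccc(OCc3ccccc3)c(Oc3cccc(C[P+](c4ccccc4)(c4ccccc4)c4ccccc4)c3)c2)cc1.[Br-] | intermediate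
7 | isovanillin | COc1ccc(C=O)cc1O | starting material
8 | 3-[(tert-butyldimethylsilyl)oxy]-4-methoxybenzaldehyde | COc1ccc(C=O)cc1O[Si](C)(C)C(C)(C)C | intermediate
9 | methyl 4-[2-[4-(benzyloxy)-3-[3-[2-[3-[(tert-butyldimethylsilyl)oxy]-4-methoxyphenyl]ethenyl]phenoxy]phenyl]ethenyl]benzoate (mixture of alkene isomers) | COC(=O)c1ccc(C=Cc2ccc(OCc3ccccc3)c(Oc3cccc(C=Cc4ccc(OC)c(O[Si](C)(C)C(C)(C)C)c4)c3)c2)cc1 | intermediate
10 | methyl 4-[2-[4-(benzyloxy)-3-[3-[2-[3-[(tert-butyldimethylsilyl)oxy]-4-methoxyphenyl]ethyl]phenoxy]phenyl]ethyl]benzoate | COC(=O)c1ccc(CCc2ccc(OCc3ccccc3)c(Oc3cccc(CCc4ccc(OC)c(O[Si](C)(C)C(C)(C)C)c4)c3)c2)cc1 | intermediate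
11 | methyl 4-[2-[4-(benzyloxy)-3-[3-[2-(3-hydroxy-4-methoxyphenyl)ethyl]phenoxy]phenyl]ethyl]benzoate | COC(=O)c1ccc(CCc2ccc(OCc3ccccc3)c(Oc3cccc(CCc4ccc(OC)c(O)c4)c3)c2)cc1 | intermediate (not isolated)
12 | 4-[2-[4-(benzyloxy)-3-[3-[2-(3-hydroxy-4-methoxyphenyl)ethyl]phenoxy]phenyl]ethyl]benzoic acid | OC(=O)c1ccc(CCc2ccc(OCc3ccccc3)c(Oc3cccc(CCc4ccc(OC)c(O)c4)c3)c2)cc1 | intermediate
13 | 20-membered aryl ester macrocycle (ring A O–C(=O)–ring B), ring C phenol as benzyl ether | COc1ccc2cc1OC(=O)c1ccc(cc1)CCc1ccc(OCc3ccccc3)c(c1)Oc1cccc(c1)CC2 | intermediate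
14 | O-benzyl ether of the target, 19-membered macrocycle | COc1ccc2cc1Oc1ccc(cc1)CCc1ccc(OCc3ccccc3)c(c1)Oc1cccc(c1)CC2 | intermediate
15 | CNP0132125.0 (no stereocentres) | COc1ccc2cc1Oc1ccc(cc1)CCc1ccc(O)c(c1)Oc1cccc(c1)CC2 | target

**Totals**

Total step count: 10 (step 4 lies on a side branch).
Longest linear sequence: 9 steps (1, 2, 3, 5, 6, 7, 8, 9, 10).

**Steps most likely to fail**

Step 9. The catalytic cycle may stall after oxidative addition: CO may stay bound to nickel and shut the catalyst down, or the aryl(aryloxy)nickel intermediate may not undergo C–O reductive elimination because the benzoate has no coordinating ring nitrogen. The fallback builds the ring A–O–ring B bond by a known copper-mediated macrocyclisation and sets out from aldehyde 3.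
- Wittig olefination of 3 with commercial (4-bromobenzyl)triphenylphosphonium bromide (K2CO3, 18-crown-6, CH2Cl2, reflux) should give the bromostilbene alcohol F1.
- PPh3·HBr in refluxing MeCN should give the bromostilbene phosphonium bromide F2.
- A Wittig reaction of F2 with aldehyde 8 under the same carbonate conditions should give the silylated bromo bis-stilbene F3.
- Diimide reduction (p-toluenesulfonyl hydrazide, NaOAc, DME/H2O, reflux), which spares the aryl bromide and the benzyl ether, should give the silylated bromo bis-bibenzyl F4.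
- Tetrabutylammonium fluoride in THF should free the ring A phenol and give the bromo phenol F5.
- Intramolecular Ullmann etherification of F5 (CuI, N,N-dimethylglycine hydrochloride, Cs2CO3, dioxane, 100 °C, 2 mM) should close the 19-membered ring directly and come back to the route at compound 14.

Step 8. Intermolecular esterification may outrun ring closure (oligomerisation), or acyl transfer to the hindered ortho-methoxy phenol may be slow enough for the activated acid to rearrange. The fallback forms the aryl ester intermolecularly and closes the ring at the ring D–ring A bridge instead, setting out from stilbene 5.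
- Hydrogenation of 5 as in step 6 should give the saturated hydroxy ester F6.
- LiOH in THF/MeOH/H2O should give the hydroxy acid F7.
- PPh3·HBr in refluxing MeCN should give the carboxy phosphonium bromide F8.
- Steglich esterification of F8 with isovanillin 7 (EDC·HCl, DMAP cat., CH2Cl2, rt) should give the aryl ester formyl phosphonium bromide F9.
- An intramolecular Wittig reaction of F9 (K2CO3, 18-crown-6, CH2Cl2, reflux, slow addition, 1 mM) should give the macrocyclic stilbene lactone F10.
- Hydrogenation of F10 as in step 6 should come back to the route at compound 13.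

Step 1. Protodeboronation and oxidative homocoupling of the boronic acid, or slow arylation of the ortho-alkoxy phenol, may leave conversion low. The fallback replaces the oxidative coupling with an Ullmann-type etherification. It sets out from phenol 1, which should couple with commercial 3-iodobenzyl alcohol (CuI 10 mol%, N,N-dimethylglycine hydrochloride 30 mol%, Cs2CO3, dioxane, 90 °C). The phenoxide should react in preference to the aliphatic hydroxyl, and the sequence comes back to the route at compound 3.

**Further compounds**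

F1 | step 9 | [3-[2-(benzyloxy)-5-[2-(4-bromophenyl)ethenyl]phenoxy]phenyl]methanol (E/Z mixture) | OCc1cccc(Oc2cc(C=Cc3ccc(Br)cc3)ccc2OCc2ccccc2)c1
F2 | step 9 | [3-[2-(benzyloxy)-5-[2-(4-bromophenyl)ethenyl]phenoxy]benzyl]triphenylphosphonium bromide (E/Z mixture) | Brc1ccc(C=Cc2ccc(OCc3ccccc3)c(Oc3cccc(C[P+](c4ccccc4)(c4ccccc4)c4ccccc4)c3)c2)cc1.[Br-]
F3 | step 9 | tert-butyldimethylsilyl ether of 5-[2-[3-[2-(benzyloxy)-5-[2-(4-bromophenyl)ethenyl]phenoxy]phenyl]ethenyl]-2-methoxyphenol (mixture of alkene isomers) | COc1ccc(C=Cc2cccc(Oc3cc(C=Cc4ccc(Br)cc4)ccc3OCc3ccccc3)c2)cc1O[Si](C)(C)C(C)(C)C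
F4 | step 9 | tert-butyldimethylsilyl ether of 5-[2-[3-[2-(benzyloxy)-5-[2-(4-bromophenyl)ethyl]phenoxy]phenyl]ethyl]-2-methoxyphenol | COc1ccc(CCc2cccc(Oc3cc(CCc4ccc(Br)cc4)ccc3OCc3ccccc3)c2)cc1O[Si](C)(C)C(C)(C)C
F5 | step 9 | 5-[2-[3-[2-(benzyloxy)-5-[2-(4-bromophenyl)ethyl]phenoxy]phenyl]ethyl]-2-methoxyphenol | COc1ccc(CCc2cccc(Oc3cc(CCc4ccc(Br)cc4)ccc3OCc3ccccc3)c2)cc1O
F6 | step 8 | methyl 4-[2-[4-(benzyloxy)-3-[3-(hydroxymethyl)phenoxy]phenyl]ethyl]benzoate | COC(=O)c1ccc(CCc2ccc(OCc3ccccc3)c(Oc3cccc(CO)c3)c2)cc1
F7 | step 8 | 4-[2-[4-(benzyloxy)-3-[3-(hydroxymethyl)phenoxy]phenyl]ethyl]benzoic acid | OC(=O)c1ccc(CCc2ccc(OCc3ccccc3)c(Oc3cccc(CO)c3)c2)cc1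
F8 | step 8 | [3-[2-(benzyloxy)-5-[2-(4-carboxyphenyl)ethyl]phenoxy]benzyl]triphenylphosphonium bromide | OC(=O)c1ccc(CCc2ccc(OCc3ccccc3)c(Oc3cccc(C[P+](c4ccccc4)(c4ccccc4)c4ccccc4)c3)c2)cc1.[Br-]
F9 | step 8 | [3-[2-(benzyloxy)-5-[2-[4-[(5-formyl-2-methoxyphenoxy)carbonyl]phenyl]ethyl]phenoxy]benzyl]triphenylphosphonium bromide | COc1ccc(C=O)cc1OC(=O)c1ccc(CCc2ccc(OCc3ccccc3)c(Oc3cccc(C[P+](c4ccccc4)(c4ccccc4)c4ccccc4)c3)c2)cc1.[Br-]
F10 | step 8 | 20-membered aryl ester macrocycle with a CH=CH bridge between ring D and ring A (alkene geometry as formed) | COc1ccc2cc1OC(=O)c1ccc(cc1)CCc1ccc(OCc3ccccc3)c(c1)Oc1cccc(c1)C=C2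
F0 | step 1 | none | none
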